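The earlier runs and the new flask were computed with constants of no real substance.

Take the two earlier runs and settle how much coupling partner is worth charging in the next flask.

| setting | maple | alder | north | south-west |
|---|---|---|---|---|
| starting material | 0.10 M | 0.10 M | 0.10 M | 0.10 M |
| coupling partner | 0.099 M | 0.40 M | 0.180 M | 0.450 M |
| protic impurity | 0.020 M | 0.020 M | 0.0200 M | 0.0200 M |
| free catalyst | 0.34 mM | 0.34 mM | 0.34 mM | 0.34 mM |
| remark | run made earlier | run made earlier |  |  |
| time |  |  | 12 h | 12 h |

| run | time / h | catalyst intermediate B / % | product / % | starting material / % |
|---|---|---|---|---|
| maple | 1.50 | 0.7 | 20.1 | 60.0 |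
| maple | 4.00 | 0 | 21.9 | 58.2 |
| maple | 8.00 | 0 | 20.9 | 59.2 |
| maple | 12.0 | 0 | 21.4 | 58.8 |
| alder | 1.50 | 0 | 44.3 | 36.7 |
| alder | 4.00 | 0 | 58.9 | 21.3 |
| alder | 8.00 | 0.4 | 61.0 | 19.2 |
| alder | 12.0 | 0.7 | 60.3 | 18.8 |

(readings scatter by 0.5 percentage points)

- which of these there is most of at the end, counted by the starting material in it, north (catalyst intermediate B / starting material / product)
- which of these there is most of at the end, counted by the starting material in it, south-west (catalyst intermediate B / starting material / product)
- how much there is at the end of the one of these that leads, in percent of the starting material charged: north
- how much there is at the end of the one of these that leads, in percent of the starting material charged: south-west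

Maple held 58.2% starting material at 4.00 h and 58.8% at 12.0 h, and alder held 19.2% at 8.00 h and 18.8% at 12.0 h, so I took both as stopped with starting material still present. At the last reading, starting material plus product came to 80.2% in maple and 79.1% in alder. The protic impurity is 20.0% of the charge, so I counted 0.0800 M of starting material as usable.

I assumed a rate proportional to c(starting material) times c(coupling partner), with a catalyst that gives out at its own pace. Then the sum of the fall in c(starting material) divided by c(starting material) times c(coupling partner), taken over a whole run, belongs to the catalyst charge. Since partner falls one for one with product, the sum closes to a logarithm. It gave 3.52 L mol⁻¹ for maple and 4.01 L mol⁻¹ for alder, and this sum I call the reach of the catalyst. With partner in large excess it is the pseudo-first-order case: the logarithm of the fall in starting material is the reach times c(coupling partner).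

The two readings differ, so I drew a straight line through them against the partner charge, which gave 3.65 L mol⁻¹ for north and, extrapolating, 4.09 L mol⁻¹ for south-west. Solving the logarithm backwards, north ends at c(starting material) = 0.0446 M, which is 44.6% starting material against 35.4% product. South-west ends at 0.0151 M, which is 64.9% product. I would charge south-west.

The forecast said starting material at 44.5% for north and product at 64.5% for south-west, with “catalyst death rather than reagent exhaustion” as its ground, each figure a little below mine.

North ended at 44.3% starting material and south-west at 64.7% product. In south-west >99.9% of the catalyst stood as spent catalyst at 12.0 h, and starting material was still 15.3% at 120 h. Read back from north's end, the reach is 3.70 L mol⁻¹, beside the 3.65 L mol⁻¹ from my line.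

    coupling partner + free catalyst ⇌ catalyst intermediate A (K = 9.20 L mol⁻¹, k = 9720 L mol⁻¹ h⁻¹)
    free catalyst → spent catalyst (k = 4.08 h⁻¹)
    starting material + catalyst intermediate A → catalyst intermediate B (k = 6440 L mol⁻¹ h⁻¹)
    catalyst intermediate B → free catalyst + product (k = 225 h⁻¹)
    starting material + protic impurity → quenched substrate (k = 77.0 L mol⁻¹ h⁻¹)

A neighbour of south-west was charged alike but with 0.060 M of starting material, so I counted 0.0400 M as usable, and the reach 4.09 L mol⁻¹ gives c(starting material) = 0.006937 M, which is 11.6% starting material and 55.1% product. That flask held 7.87% and 58.8%: product led as reckoned, and it went further than the reach said.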